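**Assumption:** (+)-catechin (2R,3S) is taken as a commercial chiral-pool starting material, so C2 and C3 of the target are imported, not created. The target is read from the SMILES as the C8-linked (2R,3S)-catechin derivative.

## Retrosynthetic overview

1. Target 13 ⇐ global O-debenzylation of penta-O-benzyl ether 12.
2. Key disconnection: both C–C bonds of the Ar–CH2–Ar′ bridge in one operation ⇒ catechin-8-boronic acid 5 + formaldehyde 11 + acylphloroglucinol 10 (new boron-templated three-component coupling).
3. 5 ⇐ (+)-catechin 1 by O-benzylation, C8-selective bromination, 3-O-benzylation and Br→B exchange.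
4. 10 ⇐ 2-methylphloroglucinol 6 by C-acetylation, bis-MOM protection of the two more accessible OH groups, O-methylation of the remaining hindered OH, and MOM removal.
5. Ring order: no permanent ring is built. The chroman, its two aryl rings and the phloroglucinol ring are all purchased; only a transient 1,3,2-benzodioxaborin ring forms and is consumed in the key step.

## Route

**Step 1**
Reactants: 1, (+)-catechin
Product: 2, (2R,3S)-5,7-bis(benzyloxy)-2-[3,4-bis(benzyloxy)phenyl]chroman-3-ol
Conditions: BnBr (4.4 equiv), K2CO3, DMF, 0 °C → rt, Ar
Reagents that add atoms: benzyl bromide, BrCc1ccccc1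
Why: Williamson etherification; K2CO3 deprotonates only the four phenols, so the C3 secondary alcohol stays free and C2/C3 are untouched.

**Step 2**
Reactants: 2
Product: 3, (2R,3S)-5,7-bis(benzyloxy)-2-[3,4-bis(benzyloxy)phenyl]-8-bromochroman-3-ol
Conditions: NBS (1.0 equiv), CH2Cl2, −78 °C → rt
Reagents that add atoms: N-bromosuccinimide, O=C1CCC(=O)N1Br
Why: Electrophilic aromatic bromination; the phloroglucinol-type A ring is the most nucleophilic arene, and C8 reacts in preference to C6 (buttressed between two OBn groups), the established selectivity for tetra-O-benzyl flavan-3-ols.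

**Step 3**
Reactants: 3
Product: 4, (2R,3S)-3,5,7-tris(benzyloxy)-2-[3,4-bis(benzyloxy)phenyl]-8-bromochroman
Conditions: NaH, BnBr, n-Bu4NI (cat.), DMF, 0 °C → rt
Reagents that add atoms: benzyl bromide, BrCc1ccccc1
Why: Williamson etherification of the C3 alkoxide removes the last acidic proton before organolithium chemistry; no bond to C3 is broken, so the configuration is retained.

**Step 4**
Reactants: 4
Product: 5, [(2R,3S)-3,5,7-tris(benzyloxy)-2-[3,4-bis(benzyloxy)phenyl]chroman-8-yl]boronic acid
Conditions: n-BuLi (1.1 equiv), THF, −78 °C, 10 min; B(OMe)3, −78 → 0 °C; aq NH4Cl; no chromatography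
Reagents that add atoms: trimethyl borate, COB(OC)OC; water, O
Why: Bromine–lithium exchange at −78 °C is faster than benzylic or C2–H deprotonation, and borate trapping followed by hydrolysis places boron exactly at C8.

**Step 5**
Reactants: 6, 2-methylphloroglucinol (2,4,6-trihydroxytoluene)
Product: 7, 1-(2,4,6-trihydroxy-3-methylphenyl)ethanone
Conditions: Ac2O (1.1 equiv), BF3·OEt2, rt; aq NaOAc
Reagents that add atoms: acetic anhydride, CC(=O)OC(C)=O
Why: Friedel–Crafts C-acylation; the two free ring positions of 6 are equivalent, so one mono-ketone forms, and its BF2 chelate is deactivated toward a second acylation.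

**Step 6**
Reactants: 7
Product: 8, 1-[2-hydroxy-4,6-bis(methoxymethoxy)-3-methylphenyl]ethanone
Conditions: MOMCl (2.2 equiv), i-Pr2NEt, CH2Cl2, 0 °C → rt
Reagents that add atoms: chloromethyl methyl ether, COCCl
Why: Selective O-alkylation; the para-OH and the less hindered ortho-OH (next to C–H) react, while the OH flanked by the C-methyl and the acetyl group is the most hindered and most strongly hydrogen-bonded and stays free.

**Step 7**
Reactants: 8
Product: 9, 1-[2-methoxy-4,6-bis(methoxymethoxy)-3-methylphenyl]ethanone
Conditions: MeI, K2CO3, DMF, 45 °C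
Reagents that add atoms: iodomethane, CI
Why: Williamson O-methylation of the only remaining phenol fixes the methoxy group between the C-methyl and acetyl groups; MOM acetals are base-stable.

**Step 8**
Reactants: 9
Product: 10, 1-(4,6-dihydroxy-2-methoxy-3-methylphenyl)ethanone
Conditions: 3 M HCl, MeOH, 50 °C
Reagents that add atoms: none
Why: Acid-catalysed acetal cleavage removes both MOM groups; the aryl methyl ether and ketone are inert, leaving one free ring carbon flanked by two OH groups.

**Step 9 (key step)**
Reactants: 5, catechin-8-boronic acid; 10, acylphloroglucinol; 11, paraformaldehyde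
Product: 12, 1-[3-({(2R,3S)-3,5,7-tris(benzyloxy)-2-[3,4-bis(benzyloxy)phenyl]chroman-8-yl}methyl)-2,4-dihydroxy-6-methoxy-5-methylphenyl]ethanone
Conditions: 5 (1.0 equiv), 10 (1.1 equiv), (CH2O)n (1.5 equiv), 4 Å MS, PhMe, 70 °C; then HFIP (20 vol %), rt; pH 7 buffer work-up
Reagents that add atoms: formaldehyde (as paraformaldehyde), C=O (only the CH2 carbon is retained)
Why: Proposed new method: a boron-templated three-component "methylene stitching" in which boronic acid 5 esterifies a phenolic OH of 10 and delivers CH2O to the only free ortho carbon (as in phenylboronic acid/formaldehyde ortho-hydroxymethylation of phenols) to give a 2-aryl-4H-1,3,2-benzodioxaborin, after which ionisation of its benzylic C–O bond (HFIP, assisted by the second ortho-OH) gives a boron-bound o-quinone methide whose boronate transfers the very electron-rich catechin aryl group, ipso at C8, to the CH2 terminus through a six-membered transition state, so the bridge forms exactly where boron was on one ring and at the sole free position on the other, with boron lost as boric acid and C2/C3 untouched; the closest known reaction types are the Petasis borono-Mannich aryl transfer, aryl/alkenylboronate conjugate addition to o-quinone methides, and Nagata-type benzodioxaborin formation, none of which uses the boron aryl group as the transferred nucleophile in a formaldehyde-derived borin.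

**Step 10**
Reactants: 12
Product: 13, Pilosanol N, 1-[3-({(2R,3S)-2-(3,4-dihydroxyphenyl)-3,5,7-trihydroxychroman-8-yl}methyl)-2,4-dihydroxy-6-methoxy-5-methylphenyl]ethanone
Conditions: H2 (1 atm), 20% Pd(OH)2/C, THF/MeOH (1:1), rt; filter under Ar, Sephadex LH-20
Reagents that add atoms: none
Why: Catalytic hydrogenolysis cleaves all five benzyl ethers under neutral conditions, which leaves the aryl methyl ether, the chelated aryl ketone, the diarylmethane and the C2–O1 bond intact and avoids base-induced C2 epimerisation or methylene-bridge scrambling.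

## Compound list

1 | (+)-catechin, (2R,3S) | Oc1cc(O)c2c(c1)O[C@H](c1ccc(O)c(O)c1)[C@@H](O)C2 | starting material
2 | 5,7,3′,4′-tetra-O-benzyl-(+)-catechin | c1c(OCc2ccccc2)cc(OCc2ccccc2)c2c1O[C@H](c1ccc(OCc3ccccc3)c(OCc3ccccc3)c1)[C@@H](O)C2 | intermediate
3 | 8-bromo-5,7,3′,4′-tetra-O-benzylcatechin | Brc1c(OCc2ccccc2)cc(OCc2ccccc2)c2c1O[C@H](c1ccc(OCc3ccccc3)c(OCc3ccccc3)c1)[C@@H](O)C2 | intermediate
4 | 8-bromo-3,5,7,3′,4′-penta-O-benzylcatechin | Brc1c(OCc2ccccc2)cc(OCc2ccccc2)c2c1O[C@H](c1ccc(OCc3ccccc3)c(OCc3ccccc3)c1)[C@@H](OCc1ccccc1)C2 | intermediate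
5 | penta-O-benzylcatechin-8-ylboronic acid | OB(O)c1c(OCc2ccccc2)cc(OCc2ccccc2)c2c1O[C@H](c1ccc(OCc3ccccc3)c(OCc3ccccc3)c1)[C@@H](OCc1ccccc1)C2 | intermediate
6 | 2-methylphloroglucinol | Cc1c(O)cc(O)cc1O | starting material
7 | 1-(2,4,6-trihydroxy-3-methylphenyl)ethanone | CC(=O)c1c(O)cc(O)c(C)c1O | intermediate
8 | 1-[2-hydroxy-4,6-bis(methoxymethoxy)-3-methylphenyl]ethanone | CC(=O)c1c(OCOC)cc(OCOC)c(C)c1O | intermediate
9 | 1-[2-methoxy-4,6-bis(methoxymethoxy)-3-methylphenyl]ethanone | CC(=O)c1c(OCOC)cc(OCOC)c(C)c1OC | intermediate
10 | 1-(4,6-dihydroxy-2-methoxy-3-methylphenyl)ethanone | COc1c(C)c(O)cc(O)c1C(C)=O | intermediate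
11 | paraformaldehyde (formaldehyde source) | C=O | starting material
12 | penta-O-benzyl pilosanol N | COc1c(C)c(O)c(Cc2c(OCc3ccccc3)cc(OCc3ccccc3)c3c2O[C@H](c2ccc(OCc4ccccc4)c(OCc4ccccc4)c2)[C@@H](OCc2ccccc2)C3)c(O)c1C(C)=O | intermediate
13 | Pilosanol N | COc1c(C)c(O)c(Cc2c(O)cc(O)c3c2O[C@H](c2ccc(O)c(O)c2)[C@@H](O)C3)c(O)c1C(C)=O | target

## Summary

Total steps: 10. Longest linear sequence: 6 (steps 1, 2, 3, 4, 9, 10); the acylphloroglucinol branch is 4 steps (5–8).

Steps most likely to fail:

1. **Step 9 (proposed new coupling).** Risks are protodeboronation of 5, formation of the symmetric methylene-bis dimer of 10, and stray attack at C6 of the catechin ring. Fallback (known chemistry): treat 4 with n-BuLi then DMF to give the 8-carbaldehyde, reduce with NaBH4 to the 8-hydroxymethyl compound, and run an acid-catalysed Friedel–Crafts benzylation of 10 (cat. Sc(OTf)3 or TsOH, CH2Cl2) at its only free position to reach the same 12. Regiochemistry is still fixed by the C8 bromide.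

2. **Step 4 (2,6-dialkoxyarylboronic acid).** Risks are competing benzylic lithiation and protodeboronation on work-up or storage. Fallback: replace the organolithium route with Pd-catalysed Miyaura borylation of 4 (B2pin2, Pd/SPhos, KOAc), convert the pinacol boronate to the bench-stable trifluoroborate (KHF2), and hydrolyse it to the boronic acid immediately before the coupling.

3. **Step 6 (regioselective bis-MOM protection).** The risk is the isomeric bis-ether, which would put the methoxy group on the wrong oxygen. Fallback: start from symmetric 2,4,6-trihydroxyacetophenone, where bis-MOM protection can give only one product. Then iodinate ortho to the free OH (NIS), O-methylate, install the C-methyl by Suzuki–Miyaura coupling (trimethylboroxine, Pd(dppf)Cl2), and remove MOM with HCl/MeOH to reach 10. This fixes the O-methyl position before the C-methyl is introduced.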